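**Plan**
1. Retrosynthetic cuts, in order: the three aryl O–CH3 bonds, the side-chain ketone mask and the benzyl ester; then the ring A bond between the ester-bearing carbon (ring C1) and the chain-bearing carbon (ring C6); then the depside acyl–O bond (acylketene + ring B phenol); then two chain C–C bonds (C6–C7, C4–C5); last the C–CO2H bond of ring B.
2. Enabling feature: ring A carries oxygen on C2 and C4, the ester carbon on C1 and the CH2 of the 2-oxoheptyl chain on C6. It is therefore an aldol-folded 3,5,7-trioxo acid (chain C1 = ester carbonyl … C9 = side-chain ketone carbon) whose carboxyl oxygen is O4 of ring B, so ring B can sit on the ester before ring A exists, with C9 held as a dioxolane.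
3. Forward: the chain is built on a dioxinone by two acylations (C4–C5, then C6–C7). Ring B comes from olivetol by carboxylation and benzyl ester formation, its chelated 2-hydroxyl left free. The halves are joined by thermal acylketene capture at the 4-hydroxyl of ring B.
4. Ring A, the only ring made, then closes by aldol addition and dehydration. The three phenols are methylated together, the dioxolane is hydrolysed and the benzyl ester is hydrogenolysed.
5. Stereochemistry: the target has no stereocentre and no stereogenic double bond, so nothing is set or preserved; the only sp3 stereocentres on the route are transient (carbinol 12).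

Key step: step 8

Remark: the target is achiral, so "single enantiomer" means the single compound drawn. Compounds 1, 4 and 7, methyl magnesium carbonate solution, LDA and LiHMDS solutions are taken as commercial.

**Step 1**
Reactants: 1 methyl 3-oxooctanoate
Product: 2 methyl 2-(2-pentyl-1,3-dioxolan-2-yl)acetate
Conditions: HOCH2CH2OH (3 equiv), p-TsOH·H2O (5 mol %), PhMe, reflux, Dean–Stark
Reagents that add atoms: ethylene glycol, OCCO
Why: Acid-catalysed ketalisation with azeotropic water removal is routine for the ketone of a β-keto ester, and the dioxolane masks the future C9 carbonyl so that the later polyketone has only one set of doubly activated methylenes.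

**Step 2**
Reactants: 2 methyl 2-(2-pentyl-1,3-dioxolan-2-yl)acetate
Product: 3 N-methoxy-N-methyl-2-(2-pentyl-1,3-dioxolan-2-yl)acetamide
Conditions: MeNH(OMe)·HCl (1.5 equiv), i-PrMgCl (3 equiv), THF, −20 → 0 °C
Reagents that add atoms: N,O-dimethylhydroxylamine hydrochloride, CNOC.Cl
Why: Direct aminolysis of an ester by the chloromagnesium amide of N,O-dimethylhydroxylamine (Weinreb amide formation) is reliable for enolisable esters at low temperature and does not touch the ketal.

**Step 3**
Reactants: 4 2,2,6-trimethyl-4H-1,3-dioxin-4-one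
Product: 5 2,2-dimethyl-6-(2-oxopropyl)-4H-1,3-dioxin-4-one
Conditions: 4 (2 equiv), LiHMDS (2 equiv), THF, −78 °C; AcCl (1 equiv), −78 → −20 °C
Reagents that add atoms: acetyl chloride, CC(Cl)=O
Why: Deprotonation of the 6-methyl group (vinylogous to the lactone carbonyl) and C-acylation of that carbon by the acid chloride is the standard Claisen-type entry to 6-(2-oxoalkyl)dioxinones, the second equivalent of enolised 4 acting as base for the more acidic product.

**Step 4**
Reactants: 5 2,2-dimethyl-6-(2-oxopropyl)-4H-1,3-dioxin-4-one; 3 N-methoxy-N-methyl-2-(2-pentyl-1,3-dioxolan-2-yl)acetamide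
Product: 6 2,2-dimethyl-6-[2,4-dioxo-5-(2-pentyl-1,3-dioxolan-2-yl)pentyl]-4H-1,3-dioxin-4-one
Conditions: LDA (2.1 equiv), THF, −78 °C; then 3, −78 → −40 °C; sat. aq NH4Cl
Reagents that add atoms: none
Why: Double deprotonation of the keto-dioxinone and Claisen-type acylation at the terminal, more basic carbon by a Weinreb amide should give the diketo-dioxinone, because the chelated tetrahedral adduct persists until work-up and so prevents over-addition and quenching of the dianion by the product.

**Step 5**
Reactants: 7 olivetol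
Product: 8 olivetolic acid (2,4-dihydroxy-6-pentylbenzoic acid)
Conditions: methyl magnesium carbonate (2 M in DMF, 5 equiv), 120 °C, N2 sweep; then ice-cold 1 M HCl
Reagents that add atoms: methyl magnesium carbonate, COC(=O)O[Mg]OC
Why: Kolbe–Schmitt-type ortho-carboxylation through a chelated magnesium phenoxide is the established way from 5-alkylresorcinols to 2,4-dihydroxy-6-alkylbenzoic acids, the chelate protecting the acid from decarboxylation until the cold acid quench; any 2,6-dihydroxy isomer would be removed after step 6.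

**Step 6**
Reactants: 8 olivetolic acid
Product: 9 benzyl 2,4-dihydroxy-6-pentylbenzoate
Conditions: BnBr (1.05 equiv), KHCO3 (1.2 equiv), DMF, rt
Reagents that add atoms: benzyl bromide, BrCc1ccccc1
Why: Hydrogencarbonate ionises only the carboxylic acid, so SN2 alkylation of the carboxylate should give the benzyl ester without O-benzylation of either phenol.

**Step 7**
Reactants: 6 2,2-dimethyl-6-[2,4-dioxo-5-(2-pentyl-1,3-dioxolan-2-yl)pentyl]-4H-1,3-dioxin-4-one; 9 benzyl 2,4-dihydroxy-6-pentylbenzoate
Product: 11 benzyl 2-hydroxy-6-pentyl-4-{[3,5,7-trioxo-8-(2-pentyl-1,3-dioxolan-2-yl)octanoyl]oxy}benzoate, via acylketene 10 (not isolated)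
Conditions: 9 (1.2 equiv), PhMe (0.05 M), 110 °C; evaporate, use crude (keto–enol mixture)
Reagents that add atoms: none
Why: Thermal retro-hetero-Diels–Alder cleavage of the dioxinone releases acetone and an acylketene that should acylate the free 4-hydroxyl of 9 in preference to the 2-hydroxyl, which is hydrogen-bonded to and flanked by the benzyl ester, the same site selectivity as in classical depside esterifications, and the excess of phenol counters lactonisation of the ketene onto its own C5 enol.

**Step 8**
Reactants: 11 benzyl 2-hydroxy-6-pentyl-4-{[3,5,7-trioxo-8-(2-pentyl-1,3-dioxolan-2-yl)octanoyl]oxy}benzoate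
Product: 13 benzyl 4-({2,4-dihydroxy-6-[(2-pentyl-1,3-dioxolan-2-yl)methyl]benzoyl}oxy)-2-hydroxy-6-pentylbenzoate, via aldol carbinol 12 (not isolated)
Conditions: Et3N (2 equiv), CH2Cl2, 0 °C → rt; then AcOH, rt
Reagents that add atoms: none
Why: Triethylamine ionises the C2 methylene, flanked by the aryl ester carbonyl C1 and the C3 ketone, and this carbon adds to the C7 ketone to give the six-membered carbinol 12 (ring atoms C2–C7), which loses water and enolises at C3 and C5 to the aromatic 2,4-dihydroxybenzoate, the acid treatment completing the dehydration. The closest known reaction is the base-mediated aldol cyclisation and aromatisation of 3,5,7-trioxo alkyl esters obtained from dioxinone-derived acylketenes, which gives resorcylates. The ring closes in a favoured 6-(enolexo)-exo-trig mode, the nucleophilic carbon being delocalised into C1 and C3 and the C7 carbonyl oxygen lying outside the new ring. No stereocentre remains, since the carbinol centre of 12 is lost on aromatisation. The step needs C2-to-C7 aldol addition to win over Claisen attack of C6 on the aryl ester, over lactonisation or ketene formation with loss of the ring B phenoxide, and over the alternative C8-to-C3 aldol. The dioxolane at C9 leaves C8 activated by one carbonyl only and removes C9 as an electrophile, and a weak amine base in an aprotic, alcohol-free solvent at low temperature favours addition to the ketone over attack at, or ionisation of, the ester.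

**Step 9**
Reactants: 13 benzyl 4-({2,4-dihydroxy-6-[(2-pentyl-1,3-dioxolan-2-yl)methyl]benzoyl}oxy)-2-hydroxy-6-pentylbenzoate
Product: 14 benzyl 4-({2,4-dimethoxy-6-[(2-pentyl-1,3-dioxolan-2-yl)methyl]benzoyl}oxy)-2-methoxy-6-pentylbenzoate
Conditions: MeI (10 equiv), K2CO3 (6 equiv), acetone, 56 °C (sealed)
Reagents that add atoms: iodomethane, CI
Why: Williamson O-methylation with excess reagent at reflux should also alkylate the two chelated ortho-hydroxyls, as in the classical permethylation of depsides, while the doubly ortho-substituted aryl ester, the benzyl ester and the ketal are inert to carbonate in acetone.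

**Step 10**
Reactants: 14 benzyl 4-({2,4-dimethoxy-6-[(2-pentyl-1,3-dioxolan-2-yl)methyl]benzoyl}oxy)-2-methoxy-6-pentylbenzoate
Product: 15 benzyl 4-{[2,4-dimethoxy-6-(2-oxoheptyl)benzoyl]oxy}-2-methoxy-6-pentylbenzoate
Conditions: 1 M aq HCl/THF (1:4), rt, short reaction time
Reagents that add atoms: water, O
Why: Acid-catalysed hydrolysis of a dialkyl-ketone dioxolane proceeds in dilute aqueous acid at room temperature, where both esters are stable, and the mild, brief treatment should keep the liberated ketone from enol-lactonising onto the neighbouring aryl ester (isocoumarin formation with loss of ring B).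

**Step 11**
Reactants: 15 benzyl 4-{[2,4-dimethoxy-6-(2-oxoheptyl)benzoyl]oxy}-2-methoxy-6-pentylbenzoate
Product: 16 4-{[2,4-dimethoxy-6-(2-oxoheptyl)benzoyl]oxy}-2-methoxy-6-pentylbenzoic acid (target)
Conditions: H2 (1 atm), 10 % Pd/C, EtOAc, rt
Reagents that add atoms: none
Why: Catalytic hydrogenolysis of the benzyl ester is neutral and should leave the aryl ester, the dialkyl ketone and the aryl methyl ethers untouched.

**Compound list**
1 | methyl 3-oxooctanoate | CCCCCC(=O)CC(=O)OC | starting material
2 | methyl 2-(2-pentyl-1,3-dioxolan-2-yl)acetate | CCCCCC1(CC(=O)OC)OCCO1 | intermediate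
3 | N-methoxy-N-methyl-2-(2-pentyl-1,3-dioxolan-2-yl)acetamide | CCCCCC1(CC(=O)N(C)OC)OCCO1 | intermediate
4 | 2,2,6-trimethyl-4H-1,3-dioxin-4-one | CC1=CC(=O)OC(C)(C)O1 | starting material
5 | 2,2-dimethyl-6-(2-oxopropyl)-4H-1,3-dioxin-4-one | CC(=O)CC1=CC(=O)OC(C)(C)O1 | intermediate
6 | 2,2-dimethyl-6-[2,4-dioxo-5-(2-pentyl-1,3-dioxolan-2-yl)pentyl]-4H-1,3-dioxin-4-one | CCCCCC1(CC(=O)CC(=O)CC2=CC(=O)OC(C)(C)O2)OCCO1 | intermediate
7 | olivetol (5-pentylbenzene-1,3-diol) | CCCCCc1cc(O)cc(O)c1 | starting material
8 | olivetolic acid (2,4-dihydroxy-6-pentylbenzoic acid) | CCCCCc1cc(O)cc(O)c1C(=O)O | intermediate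
9 | benzyl 2,4-dihydroxy-6-pentylbenzoate | CCCCCc1cc(O)cc(O)c1C(=O)OCc1ccccc1 | intermediate
10 | 8-(2-pentyl-1,3-dioxolan-2-yl)oct-1-ene-1,3,5,7-tetrone (acylketene) | CCCCCC1(CC(=O)CC(=O)CC(=O)C=C=O)OCCO1 | intermediate (not isolated)
11 | benzyl 2-hydroxy-6-pentyl-4-{[3,5,7-trioxo-8-(2-pentyl-1,3-dioxolan-2-yl)octanoyl]oxy}benzoate | CCCCCC1(CC(=O)CC(=O)CC(=O)CC(=O)Oc2cc(CCCCC)c(C(=O)OCc3ccccc3)c(O)c2)OCCO1 | intermediate
12 | benzyl 2-hydroxy-4-[({2-hydroxy-4,6-dioxo-2-[(2-pentyl-1,3-dioxolan-2-yl)methyl]cyclohexyl}carbonyl)oxy]-6-pentylbenzoate (aldol carbinol, racemic, configuration undefined) | CCCCCC1(CC2(O)CC(=O)CC(=O)C2C(=O)Oc2cc(CCCCC)c(C(=O)OCc3ccccc3)c(O)c2)OCCO1 | intermediate (not isolated)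
13 | benzyl 4-({2,4-dihydroxy-6-[(2-pentyl-1,3-dioxolan-2-yl)methyl]benzoyl}oxy)-2-hydroxy-6-pentylbenzoate | CCCCCC1(Cc2cc(O)cc(O)c2C(=O)Oc2cc(CCCCC)c(C(=O)OCc3ccccc3)c(O)c2)OCCO1 | intermediate
14 | benzyl 4-({2,4-dimethoxy-6-[(2-pentyl-1,3-dioxolan-2-yl)methyl]benzoyl}oxy)-2-methoxy-6-pentylbenzoate | CCCCCC1(Cc2cc(OC)cc(OC)c2C(=O)Oc2cc(CCCCC)c(C(=O)OCc3ccccc3)c(OC)c2)OCCO1 | intermediate
15 | benzyl 4-{[2,4-dimethoxy-6-(2-oxoheptyl)benzoyl]oxy}-2-methoxy-6-pentylbenzoate | CCCCCC(=O)Cc1cc(OC)cc(OC)c1C(=O)Oc1cc(CCCCC)c(C(=O)OCc2ccccc2)c(OC)c1 | intermediate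
16 | 4-{[2,4-dimethoxy-6-(2-oxoheptyl)benzoyl]oxy}-2-methoxy-6-pentylbenzoic acid | CCCCCC(=O)Cc1cc(OC)cc(OC)c1C(=O)Oc1cc(CCCCC)c(C(=O)O)c(OC)c1 | target

**Step count**
Total: 11 steps. Longest linear sequence: 8 steps (1, 2, 4, 7, 8, 9, 10, 11, from methyl 3-oxooctanoate).

**Steps most likely to fail**

Step 8 (key step). The C2 carbanion may expel the ring B phenoxide, giving a ketene that lactonises to a 4-hydroxy-2-pyranone, or C6 may attack the aryl ester in a Claisen closure, faster than C2 adds to C7. The fallback sets out from 6 and performs the same aldol–dehydration, forming the same ring bond, with the dioxinone itself as the carboxyl mask, so that no aryloxide leaving group is present. Et3N in CH2Cl2 followed by AcOH should give 7-hydroxy-2,2-dimethyl-5-[(2-pentyl-1,3-dioxolan-2-yl)methyl]-4H-1,3-benzodioxin-4-one F1. MeI and K2CO3 in acetone then give 7-methoxy-2,2-dimethyl-5-[(2-pentyl-1,3-dioxolan-2-yl)methyl]-4H-1,3-benzodioxin-4-one F2. Irradiation of F2 at about 300 nm in CH2Cl2 in the presence of 9 releases acetone and a quinone ketene, which the 4-hydroxyl of 9 should capture (photochemical acylation, known for hindered salicylate esters). This gives benzyl 2-hydroxy-4-({2-hydroxy-4-methoxy-6-[(2-pentyl-1,3-dioxolan-2-yl)methyl]benzoyl}oxy)-6-pentylbenzoate F3. Methylation of its two chelated hydroxyls (MeI, K2CO3, acetone, reflux) returns to the route at 14.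

Step 7. Capture of the acylketene by a weakly nucleophilic phenol may lose to intramolecular capture by the C5 enol (pyranone formation), or acylation may spread to the chelated 2-hydroxyl. The fallback sets out from 6 and uses no ketene–phenol capture at all. Heating 6 with benzyl alcohol in toluene at 110 °C should give benzyl 3,5,7-trioxo-8-(2-pentyl-1,3-dioxolan-2-yl)octanoate F4. The well-precedented aldol aromatisation of this alkyl ester (Et3N, CH2Cl2, then AcOH) gives benzyl 2,4-dihydroxy-6-[(2-pentyl-1,3-dioxolan-2-yl)methyl]benzoate F5. Methylation (MeI, K2CO3, acetone) gives benzyl 2,4-dimethoxy-6-[(2-pentyl-1,3-dioxolan-2-yl)methyl]benzoate F6. Hydrogenolysis (H2, Pd/C, EtOAc) gives 2,4-dimethoxy-6-[(2-pentyl-1,3-dioxolan-2-yl)methyl]benzoic acid F7, in which the ketal denies the activated acid an enolisable ketone to lactonise onto. Classical depside esterification of F7 with the 4-hydroxyl of 9 (DCC, catalytic DMAP, CH2Cl2) gives benzyl 4-({2,4-dimethoxy-6-[(2-pentyl-1,3-dioxolan-2-yl)methyl]benzoyl}oxy)-2-hydroxy-6-pentylbenzoate F8. Methylation of its one remaining hydroxyl (MeI, K2CO3, acetone) rejoins the route at 14.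

Step 4. Proton transfer may replace acylation: the dianion can deprotonate the α-methylene of amide 3, with β-elimination opening the dioxolane, or conversion may simply stall. The fallback sets out from 3 and 5 and replaces the acylation by an aldol addition and an oxidation. Reduction of 3 with DIBAL-H (THF, −78 °C) should give 2-(2-pentyl-1,3-dioxolan-2-yl)acetaldehyde F9. Addition of the dianion of 5 (LDA, 2 equiv, THF, −78 °C) to F9 gives 6-[4-hydroxy-2-oxo-5-(2-pentyl-1,3-dioxolan-2-yl)pentyl]-2,2-dimethyl-4H-1,3-dioxin-4-one F10, racemic. Oxidation of the β-hydroxy ketone with Dess–Martin periodinane (CH2Cl2) removes that stereocentre and rejoins the route at 6.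

**Further compounds**
F1 | step 8 | 7-hydroxy-2,2-dimethyl-5-[(2-pentyl-1,3-dioxolan-2-yl)methyl]-4H-1,3-benzodioxin-4-one | CCCCCC1(Cc2cc(O)cc3OC(C)(C)OC(=O)c23)OCCO1
F2 | step 8 | 7-methoxy-2,2-dimethyl-5-[(2-pentyl-1,3-dioxolan-2-yl)methyl]-4H-1,3-benzodioxin-4-one | CCCCCC1(Cc2cc(OC)cc3OC(C)(C)OC(=O)c23)OCCO1
F3 | step 8 | benzyl 2-hydroxy-4-({2-hydroxy-4-methoxy-6-[(2-pentyl-1,3-dioxolan-2-yl)methyl]benzoyl}oxy)-6-pentylbenzoate | CCCCCC1(Cc2cc(OC)cc(O)c2C(=O)Oc2cc(CCCCC)c(C(=O)OCc3ccccc3)c(O)c2)OCCO1
F4 | step 7 | benzyl 3,5,7-trioxo-8-(2-pentyl-1,3-dioxolan-2-yl)octanoate | CCCCCC1(CC(=O)CC(=O)CC(=O)CC(=O)OCc2ccccc2)OCCO1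
F5 | step 7 | benzyl 2,4-dihydroxy-6-[(2-pentyl-1,3-dioxolan-2-yl)methyl]benzoate | CCCCCC1(Cc2cc(O)cc(O)c2C(=O)OCc2ccccc2)OCCO1
F6 | step 7 | benzyl 2,4-dimethoxy-6-[(2-pentyl-1,3-dioxolan-2-yl)methyl]benzoate | CCCCCC1(Cc2cc(OC)cc(OC)c2C(=O)OCc2ccccc2)OCCO1
F7 | step 7 | 2,4-dimethoxy-6-[(2-pentyl-1,3-dioxolan-2-yl)methyl]benzoic acid | CCCCCC1(Cc2cc(OC)cc(OC)c2C(=O)O)OCCO1
F8 | step 7 | benzyl 4-({2,4-dimethoxy-6-[(2-pentyl-1,3-dioxolan-2-yl)methyl]benzoyl}oxy)-2-hydroxy-6-pentylbenzoate | CCCCCC1(Cc2cc(OC)cc(OC)c2C(=O)Oc2cc(CCCCC)c(C(=O)OCc3ccccc3)c(O)c2)OCCO1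
F9 | step 4 | 2-(2-pentyl-1,3-dioxolan-2-yl)acetaldehyde | CCCCCC1(CC=O)OCCO1
F10 | step 4 | 6-[4-hydroxy-2-oxo-5-(2-pentyl-1,3-dioxolan-2-yl)pentyl]-2,2-dimethyl-4H-1,3-dioxin-4-one (racemic) | CCCCCC1(CC(O)CC(=O)CC2=CC(=O)OC(C)(C)O2)OCCO1
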